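**Retrosynthetic overview**

1. 30 ⇒ 29 (acetylation of C15–OH) ⇒ 28. Ring C (the 3(2H)-furanone, O–C10–C1–C2=C3) is opened to the α′-hydroxy ynone 27 (5-endo-dig O–C3 closure), and ring B (the ten-membered carbocycle) is opened at C1–C2 (Nozaki–Hiyama–Kishi closure of iodoalkyne aldehyde 25).
2. Ring A (the α-methylene-γ-butyrolactone: O6, C6, C7, C11, C12, exocyclic C13) is taken back to the 2-ethoxy-3-methylideneoxolane 19 (lactol-ether level) and disconnected at C7–C11: a borylative 5-exo enyne cyclization of the propargylic mixed acetal 17, which sets C7 and C8 from C6 alone.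
3. Enabling feature: C13≡C11–C12–O6–C6–C7=C8 is a 1,6-enyne. C11 is the ring-A carbon that carries the exocyclic methylene, and C8, the exocyclic neighbour of ring A, is the carbon that needs oxygen, so syn addition of C11 and boron across an (E)-C7=C8 bond maps onto the target.
4. 17 ⇒ allylic alcohol 15 ⇒ enynal 7 (C2–C6 and C15, from but-2-yne-1,4-diol) + alkyne 12 (C7–C10, C1 and C14, from (R)-citramalic acid, which supplies C10), joined by a catalytic asymmetric alkenylzinc addition that sets C6.
5. Order of ring formation: ring A (step 11), ring B (step 16), ring C (step 18).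

Key step: step 11

Remark: locants follow germacranolide numbering (C1 ketone, C2=C3 furanone alkene, C4=C5 with C15 on C4, C6 lactone carbinol, C7, C8 angelate carbinol, C9 methylene, C10 quaternary carbon with methyl C14, C11/C12/C13 α-methylene lactone). Assumption: (−)-MIB, (2S)-(−)-3-exo-morpholinoisoborneol, directs alkenylzinc addition to the Si face of enal 7 as it does for simple aldehydes.

**Route**

Step 1
Reactants: 1 but-2-yne-1,4-diol
Product: 2 4-[(tert-butyldiphenylsilyl)oxy]but-2-yn-1-ol
Conditions: TBDPSCl (0.3 equiv), imidazole, THF, 0 °C to rt (diol in excess)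
Reagents that add atoms: tert-butyl(chloro)diphenylsilane, CC(C)(C)[Si](Cl)(c1ccccc1)c1ccccc1
Why: Monosilylation of the symmetric diol used in excess is a standard silyl ether formation, and the acid-stable TBDPS group is chosen so that C15–O survives steps 10 and 13.

Step 2
Reactants: 2 4-[(tert-butyldiphenylsilyl)oxy]but-2-yn-1-ol
Product: 4 (Z)-4-[(tert-butyldiphenylsilyl)oxy]-3-iodobut-2-en-1-ol, via cyclic alkenylalanate 3 (not isolated)
Conditions: NaAlH2(OCH2CH2OMe)2 (Red-Al), THF, 0 °C; then I2, −78 °C
Reagents that add atoms: iodine, II; sodium bis(2-methoxyethoxy)aluminium dihydride, [Na+].COCCO[AlH2-]OCCOC (aluminium only in 3)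
Why: Hydroxyl-directed trans-hydroalumination of the propargylic alcohol puts aluminium on the distal alkyne carbon (C4) in a five-membered chelate, and iodinolysis with retention gives the iodoalkene with iodine cis to C6, which fixes the C4=C5 geometry of the target.

Step 3
Reactants: 4 (Z)-4-[(tert-butyldiphenylsilyl)oxy]-3-iodobut-2-en-1-ol; 5 ethynyl(trimethyl)silane
Product: 6 (E)-3-{[(tert-butyldiphenylsilyl)oxy]methyl}-5-(trimethylsilyl)pent-2-en-4-yn-1-ol (alkyne cis to the CH2OH carbon)
Conditions: PdCl2(PPh3)2 (cat.), CuI (cat.), iPr2NH, THF, rt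
Reagents that add atoms: none
Why: Sonogashira coupling proceeds with retention at the alkenyl iodide and installs C3 and C2; the descriptor changes from Z to E only through CIP ranking.

Step 4
Reactants: 6 (E)-3-{[(tert-butyldiphenylsilyl)oxy]methyl}-5-(trimethylsilyl)pent-2-en-4-yn-1-ol
Product: 7 (E)-3-{[(tert-butyldiphenylsilyl)oxy]methyl}-5-(trimethylsilyl)pent-2-en-4-ynal
Conditions: MnO2, CH2Cl2, rt
Reagents that add atoms: none
Why: MnO2 oxidises the primary allylic alcohol selectively to the enal (allylic oxidation) without touching the silyl groups or the enyne.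

Step 5
Reactants: 8 (R)-citramalic acid
Product: 9 (2R)-2-methylbutane-1,2,4-triol
Conditions: BH3·SMe2, B(OMe)3, THF, 0 °C to rt; MeOH quench
Reagents that add atoms: none
Why: Borane reduces both carboxylic acids to primary alcohols (carboxylic acid reduction) and leaves the tertiary carbinol, the future C10, untouched.

Step 6
Reactants: 9 (2R)-2-methylbutane-1,2,4-triol
Product: 10 2-[(4R)-2,2,4-trimethyl-1,3-dioxolan-4-yl]ethan-1-ol
Conditions: Me2C(OMe)2, p-TsOH (cat.), acetone, rt
Reagents that add atoms: 2,2-dimethoxypropane, COC(C)(C)OC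
Why: Acid-catalysed acetonide formation under thermodynamic control prefers the five-membered dioxolane over the dioxane, protecting O1 and O10 together and leaving the C8 hydroxyl free.

Step 7
Reactants: 10 2-[(4R)-2,2,4-trimethyl-1,3-dioxolan-4-yl]ethan-1-ol
Product: 11 2-[(4R)-2,2,4-trimethyl-1,3-dioxolan-4-yl]acetaldehyde
Conditions: nPr4NRuO4 (cat.), NMO, 4 Å MS, CH2Cl2, rt
Reagents that add atoms: none
Why: Ley–Griffith oxidation converts the primary alcohol into the aldehyde under neutral conditions that the acetonide tolerates.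

Step 8
Reactants: 11 2-[(4R)-2,2,4-trimethyl-1,3-dioxolan-4-yl]acetaldehyde
Product: 12 (4R)-2,2,4-trimethyl-4-(prop-2-yn-1-yl)-1,3-dioxolane
Conditions: dimethyl (1-diazo-2-oxopropyl)phosphonate, K2CO3, MeOH, 0 °C to rt
Reagents that add atoms: dimethyl (1-diazo-2-oxopropyl)phosphonate, CC(=O)C(=[N+]=[N-])P(=O)(OC)OC
Why: Ohira–Bestmann (Seyferth–Gilbert) homologation turns the aldehyde into the terminal alkyne, the added carbon becoming C7.

Step 9
Reactants: 12 (4R)-2,2,4-trimethyl-4-(prop-2-yn-1-yl)-1,3-dioxolane; 7 (E)-3-{[(tert-butyldiphenylsilyl)oxy]methyl}-5-(trimethylsilyl)pent-2-en-4-ynal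
Product: 15 (2E,4S,5E)-6-{[(tert-butyldiphenylsilyl)oxy]methyl}-1-[(4R)-2,2,4-trimethyl-1,3-dioxolan-4-yl]-8-(trimethylsilyl)octa-2,5-dien-7-yn-4-ol, via alkenylborane 13 (not isolated), via alkenylzinc 14 (not isolated)
Conditions: Cy2BH, toluene, 0 °C to rt; Et2Zn, −78 °C; (−)-MIB (cat.), then 7, −10 °C
Reagents that add atoms: dicyclohexylborane, B(C1CCCCC1)C1CCCCC1 (boron only in 13); diethylzinc, CC[Zn]CC (zinc only in 14)
Why: syn-Hydroboration gives the (E)-alkenylborane, and boron-to-zinc exchange followed by amino-alcohol-catalysed 1,2-addition to the enal (catalytic asymmetric alkenylzinc addition) forms C6–C7 with the (E)-C7=C8 alkene, (−)-MIB delivering the alkenyl group to the Si face so that C6 is set by catalyst control (S descriptor here, the spatial arrangement of C6 in the target).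

Step 10
Reactants: 15 the (4S)-bis-allylic alcohol; 16 3,3-diethoxyprop-1-yne
Product: 17 O6-(1-ethoxyprop-2-yn-1-yl) mixed acetal of 15 (6S,10R; both epimers at the acetal carbon)
Conditions: 16 (excess), PPTS (cat.), toluene, 5 Å MS, 45 °C
Reagents that add atoms: none
Why: Acid-catalysed transacetalization (mixed acetal formation), driven by removal of ethanol, hangs C11–C13 on O6 at the lactol-ether level; the acetal centre becomes the sp2 carbon C12 in step 14, so its configuration does not matter.

Step 11
Reactants: 17 O6-(1-ethoxyprop-2-yn-1-yl) mixed acetal of 15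
Product: 19 (6R,7R,8S,10R)-2-ethoxy-3-methylideneoxolane C8 alcohol (enyne arm on C6 trans to the CH(OH)CH2-dioxolane arm on C7), via C8 pinacol boronate 18 (not isolated)
Conditions: Pd(OAc)2 (5 mol %), B2pin2, MeOH (1 equiv), toluene, 50 °C; then H2O2, pH 7 phosphate buffer, THF, 0 °C to rt
Reagents that add atoms: hydrogen peroxide, OO; bis(pinacolato)diboron, CC1(C)OB(OC1(C)C)B1OC(C)(C)C(C)(C)O1 (boron only in 18)
Why: Proposed new method: a Pd–H species formed from Pd(OAc)2, B2pin2 and MeOH should add syn to the terminal alkyne with palladium on the internal carbon C11 (alkene chelation), the alkenylpalladium then inserts the (E)-C7=C8 bond in a 5-exo-trig syn-carbopalladation that forms C7–C11 and closes the oxolane (ring A at lactol-ether level), and the secondary C8–Pd is intercepted by transmetalation with B2pin2 and C–B reductive elimination with retention before β-hydride elimination, buffered peroxide then replacing boron by oxygen with retention; the closest known reaction type is the phosphine-free Pd-catalysed borylative cyclization of carbon-, nitrogen- and oxygen-tethered 1,6-enynes to homoallylic alkylboronates, which to my knowledge has not been shown for a propargylic mixed-acetal tether with a 1,2-disubstituted alkene next to a stereocentre. C7 is set by C6: in the chair-like insertion transition state the large dienynyl group on C6 sits pseudo-equatorial with C6–H near the alkene plane, which gives the 6,7-trans ring, as in the related divalent-palladium cyclizations of secondary allylic 2-alkynoates. C8 is set by the alkene geometry, because C11 and boron add to the same face of the (E)-alkene and oxygen then takes the place of boron. The step needs chemoselectivity for the terminal alkyne over the silyl-capped enyne and for the disubstituted C7=C8 alkene over the trisubstituted, conjugated C4=C5 alkene, which sterics and the 1,6-enyne chelate should secure. The acetal tether is used instead of a propiolate ester because zerovalent palladium formed in the cycle would ionise a bis-allylic ester but leaves an acetal alone.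

Step 12
Reactants: 19 the C8 alcohol; 20 angelic acid
Product: 22 C8 angelate of 19 (6R,7R,8S,10R), via mixed anhydride 21 (not isolated)
Conditions: 20, 2,4,6-Cl3C6H2COCl, Et3N, toluene, rt; then 19, 75 °C
Reagents that add atoms: 2,4,6-trichlorobenzoyl chloride, O=C(Cl)c1c(Cl)cc(Cl)cc1Cl (only in 21)
Why: Yamaguchi esterification through the hindered mixed anhydride acylates the C8 hydroxyl, and the amine-only protocol is the usual way to avoid Z-to-E isomerisation of the angelate to the tiglate.

Step 13
Reactants: 22 C8 angelate of 19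
Product: 23 lactol 1,10-diol (2-hydroxy-3-methylideneoxolane, both anomers; C1 and C10 hydroxyls free)
Conditions: AcOH/THF/H2O (3:1:1), 35 °C
Reagents that add atoms: water, O
Why: Mild aqueous acid hydrolyses both acetals (the 2-ethoxyoxolane to the lactol and the acetonide to the diol) in one acetal hydrolysis, while the TBDPS ether, the alkynylsilane and the angelate are stable to it.

Step 14
Reactants: 23 lactol 1,10-diol
Product: 24 (6R,7R,8S,10R)-α-methylene-γ-butyrolactone C1 aldehyde (free C10 hydroxyl, trimethylsilyl on C2)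
Conditions: SO3·pyridine, DMSO, iPr2NEt, CH2Cl2, 0 °C
Reagents that add atoms: none
Why: Parikh–Doering oxidation (activated DMSO) converts the lactol into the α-methylene lactone and the primary C1 alcohol into the aldehyde in one operation, does not cleave the 1,2-diol and leaves the tertiary C10 hydroxyl untouched.

Step 15
Reactants: 24 lactone C1 aldehyde
Product: 25 iodoalkyne aldehyde (iodine on C2)
Conditions: NIS, AgNO3 (cat.), acetone, rt, dark
Reagents that add atoms: N-iodosuccinimide, O=C1CCC(=O)N1I
Why: Silver-catalysed iododesilylation exchanges the alkynyl trimethylsilyl group for iodine directly, which avoids basic desilylation in the presence of the α-methylene lactone.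

Step 16
Reactants: 25 iodoalkyne aldehyde
Product: 26 ten-membered propargylic alcohol (ring B closed; both C1 epimers)
Conditions: CrCl2 (excess), NiCl2 (cat.), THF, rt, syringe-pump addition at high dilution
Reagents that add atoms: none
Why: Nozaki–Hiyama–Kishi reaction: the alkynylchromium formed from the iodoalkyne adds selectively to the aldehyde and closes ring B at C1–C2, and both C1 epimers are used because C1 becomes a ketone.

Step 17
Reactants: 26 ten-membered propargylic alcohol
Product: 27 ten-membered α′-hydroxy ynone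
Conditions: MnO2, CH2Cl2, rt
Reagents that add atoms: none
Why: MnO2 oxidises the secondary propargylic alcohol to the ynone (propargylic oxidation) and leaves the tertiary C10 hydroxyl untouched.

Step 18
Reactants: 27 ten-membered α′-hydroxy ynone
Product: 28 15-O-TBDPS furanoheliangolide (ring C closed)
Conditions: AuCl3 (5 mol %), CH2Cl2, rt
Reagents that add atoms: none
Why: Gold-catalysed 5-endo-dig cycloisomerisation of the α′-hydroxy ynone: O10 adds to the activated alkyne at C3 and protodeauration gives the 3(2H)-furanone, the C10 configuration being untouched.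

Step 19
Reactants: 28 15-O-TBDPS furanoheliangolide
Product: 29 15-hydroxy furanoheliangolide
Conditions: HF·pyridine, pyridine, THF, 0 °C to rt
Reagents that add atoms: none
Why: Fluoride-mediated silyl ether cleavage under buffered, weakly acidic conditions frees the C15 hydroxyl without conjugate addition to the α-methylene lactone or the dienone.

Step 20
Reactants: 29 15-hydroxy furanoheliangolide
Product: 30 CNP0122132.1
Conditions: Ac2O, pyridine, DMAP (cat.), CH2Cl2, 0 °C
Reagents that add atoms: acetic anhydride, CC(=O)OC(C)=O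
Why: Acylation of the only free hydroxyl (primary, allylic) with acetic anhydride gives the acetate.

**Compound list**

1 | but-2-yne-1,4-diol | OCC#CCO | starting material
2 | 4-[(tert-butyldiphenylsilyl)oxy]but-2-yn-1-ol | OCC#CCO[Si](c1ccccc1)(c1ccccc1)C(C)(C)C | intermediate
3 | sodium cyclic alkenylalanate of 2 (five-membered O–Al–C4 chelate, two 2-methoxyethoxy groups on aluminium) | [Na+].COCCO[Al-]1(OCCOC)OCC=C1CO[Si](c1ccccc1)(c1ccccc1)C(C)(C)C | intermediate
4 | (Z)-4-[(tert-butyldiphenylsilyl)oxy]-3-iodobut-2-en-1-ol | OC/C=C(\I)CO[Si](c1ccccc1)(c1ccccc1)C(C)(C)C | intermediate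
5 | ethynyl(trimethyl)silane | C#C[Si](C)(C)C | starting material
6 | (E)-3-{[(tert-butyldiphenylsilyl)oxy]methyl}-5-(trimethylsilyl)pent-2-en-4-yn-1-ol | OC/C=C(\C#C[Si](C)(C)C)CO[Si](c1ccccc1)(c1ccccc1)C(C)(C)C | intermediate
7 | (E)-3-{[(tert-butyldiphenylsilyl)oxy]methyl}-5-(trimethylsilyl)pent-2-en-4-ynal | O=C/C=C(\C#C[Si](C)(C)C)CO[Si](c1ccccc1)(c1ccccc1)C(C)(C)C | intermediate
8 | (R)-citramalic acid, (2R)-2-hydroxy-2-methylbutanedioic acid | OC(=O)[C@@](C)(CC(=O)O)O | starting material
9 | (2R)-2-methylbutane-1,2,4-triol | OC[C@@](C)(CCO)O | intermediate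
10 | 2-[(4R)-2,2,4-trimethyl-1,3-dioxolan-4-yl]ethan-1-ol | OCC[C@]1(C)COC(C)(C)O1 | intermediate
11 | 2-[(4R)-2,2,4-trimethyl-1,3-dioxolan-4-yl]acetaldehyde | O=CC[C@]1(C)COC(C)(C)O1 | intermediate
12 | (4R)-2,2,4-trimethyl-4-(prop-2-yn-1-yl)-1,3-dioxolane | C#CC[C@]1(C)COC(C)(C)O1 | intermediate
13 | dicyclohexyl{(E)-3-[(4R)-2,2,4-trimethyl-1,3-dioxolan-4-yl]prop-1-en-1-yl}borane | C1CCCCC1B(/C=C/C[C@]2(C)COC(C)(C)O2)C1CCCCC1 | intermediate
14 | ethyl{(E)-3-[(4R)-2,2,4-trimethyl-1,3-dioxolan-4-yl]prop-1-en-1-yl}zinc | CC[Zn]/C=C/C[C@]1(C)COC(C)(C)O1 | intermediate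
15 | (2E,4S,5E)-6-{[(tert-butyldiphenylsilyl)oxy]methyl}-1-[(4R)-2,2,4-trimethyl-1,3-dioxolan-4-yl]-8-(trimethylsilyl)octa-2,5-dien-7-yn-4-ol | C[Si](C)(C)C#C/C(CO[Si](c1ccccc1)(c1ccccc1)C(C)(C)C)=C\[C@@H](O)/C=C/C[C@]1(C)COC(C)(C)O1 | intermediate
16 | 3,3-diethoxyprop-1-yne | C#CC(OCC)OCC | starting material
17 | O6-(1-ethoxyprop-2-yn-1-yl) mixed acetal of 15 (6S,10R; both acetal epimers) | C[Si](C)(C)C#C/C(CO[Si](c1ccccc1)(c1ccccc1)C(C)(C)C)=C\[C@@H](OC(OCC)C#C)/C=C/C[C@]1(C)COC(C)(C)O1 | intermediate
18 | C8 pinacol boronate of the 2-ethoxy-3-methylideneoxolane (boron where the C8 hydroxyl of 19 will stand) | C=C1C(OCC)O[C@H](/C=C(\C#C[Si](C)(C)C)CO[Si](c2ccccc2)(c2ccccc2)C(C)(C)C)[C@H]1[C@@H](B2OC(C)(C)C(C)(C)O2)C[C@]3(C)COC(C)(C)O3 | intermediate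
19 | (6R,7R,8S,10R)-2-ethoxy-3-methylideneoxolane C8 alcohol (enyne arm on C6, CH(OH)CH2-dioxolane arm on C7, 6,7-trans) | C=C1C(OCC)O[C@H](/C=C(\C#C[Si](C)(C)C)CO[Si](c2ccccc2)(c2ccccc2)C(C)(C)C)[C@H]1[C@@H](O)C[C@]3(C)COC(C)(C)O3 | intermediate
20 | angelic acid, (Z)-2-methylbut-2-enoic acid | C/C=C(/C)C(=O)O | starting material
21 | angelic 2,4,6-trichlorobenzoic anhydride | C/C=C(/C)C(=O)OC(=O)c1c(Cl)cc(Cl)cc1Cl | intermediate
22 | C8 angelate of 19 (6R,7R,8S,10R) | C=C1C(OCC)O[C@H](/C=C(\C#C[Si](C)(C)C)CO[Si](c2ccccc2)(c2ccccc2)C(C)(C)C)[C@H]1[C@@H](OC(=O)/C(C)=C\C)C[C@]3(C)COC(C)(C)O3 | intermediate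
23 | lactol 1,10-diol (2-hydroxy-3-methylideneoxolane, both anomers) | C=C1C(O)O[C@H](/C=C(\C#C[Si](C)(C)C)CO[Si](c2ccccc2)(c2ccccc2)C(C)(C)C)[C@H]1[C@@H](OC(=O)/C(C)=C\C)C[C@@](C)(O)CO | intermediate
24 | (6R,7R,8S,10R)-α-methylene-γ-butyrolactone C1 aldehyde (C10–OH free, C2–SiMe3) | C=C1C(=O)O[C@H](/C=C(\C#C[Si](C)(C)C)CO[Si](c2ccccc2)(c2ccccc2)C(C)(C)C)[C@H]1[C@@H](OC(=O)/C(C)=C\C)C[C@@](C)(O)C=O | intermediate
25 | iodoalkyne aldehyde (iodine on C2) | C=C1C(=O)O[C@H](/C=C(\C#CI)CO[Si](c2ccccc2)(c2ccccc2)C(C)(C)C)[C@H]1[C@@H](OC(=O)/C(C)=C\C)C[C@@](C)(O)C=O | intermediate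
26 | ten-membered propargylic alcohol (both C1 epimers) | C=C1C(=O)O[C@@H]2/C=C(/CO[Si](c3ccccc3)(c3ccccc3)C(C)(C)C)C#CC(O)[C@](C)(O)C[C@H](OC(=O)/C(C)=C\C)[C@@H]12 | intermediate
27 | ten-membered α′-hydroxy ynone | C=C1C(=O)O[C@@H]2/C=C(/CO[Si](c3ccccc3)(c3ccccc3)C(C)(C)C)C#CC(=O)[C@](C)(O)C[C@H](OC(=O)/C(C)=C\C)[C@@H]12 | intermediate
28 | 15-O-TBDPS furanoheliangolide | C=C1C(=O)O[C@@H]2/C=C(/CO[Si](c4ccccc4)(c4ccccc4)C(C)(C)C)C3=CC(=O)[C@@](C)(C[C@H](OC(=O)/C(C)=C\C)[C@@H]12)O3 | intermediate
29 | 15-hydroxy furanoheliangolide | C=C1C(=O)O[C@@H]2/C=C(/CO)C3=CC(=O)[C@@](C)(C[C@H](OC(=O)/C(C)=C\C)[C@@H]12)O3 | intermediate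
30 | CNP0122132.1, (6R,7R,8S,10R)-15-acetoxy-8-angeloyloxy-1-oxo-3,10-epoxygermacra-2,4(Z),11(13)-trien-12,6-olide | C=C1C(=O)O[C@@H]2/C=C(/COC(C)=O)C3=CC(=O)[C@@](C)(C[C@H](OC(=O)/C(C)=C\C)[C@@H]12)O3 | target

**Totals and risks**

Total step count: 20. Longest linear sequence: 16 steps (steps 5–8, then 9–20; the branch through steps 1–4 is equally long).

Steps most likely to fail:

1. Step 11 (Proposed new method). What may go wrong: β-hydride elimination from the secondary alkylpalladium at C8 outrunning boron transfer, or insufficient facial selectivity in the alkene insertion. The fallback uses known chemistry, sets out from 17 and comes back at 19. Shi epoxidation of the (E)-C7=C8 alkene of 17 with the enantiomer of the fructose-derived ketone (KHSO5, K2CO3, MeCN/dimethoxymethane/H2O, 0 °C; reagent control, the electron-poor trisubstituted C4=C5 alkene should react more slowly) should give the (6R,7R,8S,10R)-trans-epoxide F1, which already holds the C8–O bond of the target. Cp2TiCl (from Cp2TiCl2 and Zn), THF, rt then opens the epoxide by single-electron transfer from trivalent titanium (Nugent–RajanBabu conditions); the C7 radical cyclizes 5-exo-dig onto the acetal-tethered alkyne, trans to the C6 substituent, and the alkenyl radical is reduced, giving 19 after aqueous work-up. The C7 radical is planar, so this closure of the same C7–C11 bond does not depend on the epoxide configuration at C7.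

2. Step 16. What may go wrong: oligomerisation, or failure to close a ten-membered ring that must hold a linear alkyne next to a cis-alkene. The fallback sets out from 24 and comes back at 28, closing ring B by an aldol addition on a chain without the alkyne. Ph3PAuNTf2-catalysed hydration (H2O, dioxane) of the silyl alkyne, with loss of the silyl group, should give the C3 methyl ketone aldehyde F2. Bu2BOTf/iPr2NEt in CH2Cl2 at high dilution then adds the C2 boron enolate to the C1 aldehyde (intramolecular aldol addition) to give the ten-membered β-hydroxy ketone F3. IBX in EtOAc oxidises it to the α′-hydroxy-1,3-diketone F4, and p-TsOH in toluene cyclodehydrates F4 (O10 onto the C3 ketone, the classical 3(2H)-furanone synthesis) to 28.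

3. Step 10. What may go wrong: acid-promoted ionisation and allylic transposition of the bis-allylic alcohol, or incomplete acetal exchange. The fallback sets out from 15 and 16 and comes back at 17 without acid. Acetyl chloride with Zn(OAc)2 (cat.) converts 16 into the α-chloro ether 1-chloro-1-ethoxyprop-2-yne F5, which alkylates the hydroxyl of 15 in the presence of iPr2NEt (CH2Cl2, −40 °C) to give 17.

Further compounds
F1 | step 11 | (6R,7R,8S,10R)-7,8-trans-epoxide of mixed acetal 17 | C[Si](C)(C)C#C/C(CO[Si](c1ccccc1)(c1ccccc1)C(C)(C)C)=C\[C@@H](OC(OCC)C#C)[C@@H]1O[C@H]1C[C@]2(C)COC(C)(C)O2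
F2 | step 16 | C3 methyl ketone C1 aldehyde (hydration product of 24) | C=C1C(=O)O[C@H](/C=C(\C(C)=O)CO[Si](c2ccccc2)(c2ccccc2)C(C)(C)C)[C@H]1[C@@H](OC(=O)/C(C)=C\C)C[C@@](C)(O)C=O
F3 | step 16 | ten-membered β-hydroxy ketone (C1 carbinol, C3 ketone; both C1 epimers) | C=C1C(=O)O[C@@H]2/C=C(/CO[Si](c3ccccc3)(c3ccccc3)C(C)(C)C)C(=O)CC(O)[C@](C)(O)C[C@H](OC(=O)/C(C)=C\C)[C@@H]12
F4 | step 16 | ten-membered α′-hydroxy-1,3-diketone (C1 and C3 ketones) | C=C1C(=O)O[C@@H]2/C=C(/CO[Si](c3ccccc3)(c3ccccc3)C(C)(C)C)C(=O)CC(=O)[C@](C)(O)C[C@H](OC(=O)/C(C)=C\C)[C@@H]12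
F5 | step 10 | 1-chloro-1-ethoxyprop-2-yne | C#CC(Cl)OCC
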